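The readings were generated by integration for substances that don't exist; noise was put on by code.

- In a one-step world the starting complex ends as product, so the plateau is the whole charge.

| flask | starting complex | incoming ligand | leaving ligand | protic impurity | remark | time |
|---|---|---|---|---|---|---|
| midnight | 0.20 mM | 2.5 equiv | 5 equiv | 0.010 mM | run made earlier |  |
| summer | 0.10 mM | 2.5 equiv | 5 equiv | 0.010 mM | run made earlier |  |
| autumn | 0.15 mM | 2.5 equiv | 5 equiv | 0.010 mM | run made earlier |  |
| spring | 0.20 mM | 1.2 equiv | 5 equiv | 0.010 mM | run made earlier |  |
| grey | 0.20 mM (fed, over 4.0 min) | 2.50 equiv | 5.00 equiv | 0.0100 mM | all else is in the flask from the start; the feed brings no volume worth counting | 6.0 min |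
| violet | 0.20 mM | 2.50 equiv (fed, over 4.0 min) | 5.00 equiv | 0.0100 mM | all else is in the flask from the start; the feed brings no volume worth counting | 6.0 min |
| teal | 0.20 mM | 2.50 equiv | 5.00 equiv | 0.0100 mM | everything together at the start | 6.0 min |
| ochre | 0.20 mM | 2.50 equiv (in portions, 2, over 4.0 min) | 5.00 equiv | 0.0100 mM | first portion at the start, last at 4.0 min | 6.0 min |

| run | time / min | complex with two exchanged / % | starting complex / % |
|---|---|---|---|
| midnight | 0.250 | 17.0 | 60.4 |
| midnight | 0.500 | 36.6 | 42.1 |
| midnight | 1.00 | 59.2 | 25.0 |
| midnight | 2.00 | 78.5 | 10.6 |
| midnight | 4.00 | 90.5 | 4.1 |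
| summer | 0.667 | 23.6 | 49.7 |
| summer | 2.00 | 56.6 | 23.1 |
| summer | 3.00 | 68.8 | 14.8 |
| summer | 5.00 | 80.3 | 6.9 |
| summer | 8.00 | 85.2 | 2.4 |
| autumn | 0.500 | 26.6 | 49.7 |
| autumn | 1.00 | 48.6 | 30.7 |
| autumn | 2.00 | 70.7 | 15.0 |
| autumn | 4.00 | 85.6 | 6.2 |
| autumn | 8.00 | 92.3 | 0.6 |
| spring | 0.500 | 13.7 | 64.1 |
| spring | 1.00 | 27.4 | 51.4 |
| spring | 2.00 | 39.9 | 38.3 |
| spring | 4.00 | 49.9 | 32.3 |
| spring | 8.00 | 52.6 | 28.4 |

(standard deviation of a reading: 0.5 percentage points)

- the numbers in the tables scatter with a standard deviation of 0.5 percentage points
- a reading or a percentage of leaving ligand counts all its forms, free or not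

1. the flask with the highest amount of complex with two exchanged, in percent of the starting complex charged ("all alike" if they lie within 1.5 percentage points) (grey / violet / teal / ochre / all alike)
2. final complex with two exchanged, as a percentage of the starting complex charged, in grey
3. final complex with two exchanged, as a percentage of the starting complex charged, in violet
4. final complex with two exchanged, as a percentage of the starting complex charged, in teal
5. final complex with two exchanged, as a percentage of the starting complex charged, in ochre

- But the two read species miss 5.40% of the charge at the last midnight reading and 7.10% at the last autumn reading.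
- Impurity over charge is 5.00% and 6.67% there, so you may read a one-for-one loss of starting complex.
- Define the ceiling 95.0% as one minus impurity over charge. Grey, violet, teal and ochre share it, and it is your upper bound.
- Teal repeats the midnight recipe, so your lower bound there is the 90.5% read at 4.00 min.
- Tighten it. The gap to the ceiling is 4.5 percentage points at that reading. Starting complex fell to 0.387 of its reading over the preceding 2.00 min. Apply that factor once more: the gap becomes 1.7 points, and I commit to 93.3% for teal.
- Grey, violet and ochre have 2.00 min after their last addition, so midnight's 78.5% at that age is their rough floor.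
- In ochre, half the incoming ligand has the full 6.0 min and half has that short time. Averaging the gaps, with 16 points for the short one, gives 85.9%.
- A steady feed spreads the ages between those two, so I place grey and violet between ochre and teal.
- The forecast names teal at 92.7%, with violet 87%, grey 85% and ochre 82%, lower than my teal and ochre figures, holding that “Teal has the longest exposure to ligand”.
- The flasks give grey 86.9%, violet 88.6%, teal 93.2% and ochre 85.4%, so teal stands highest.

    starting complex + incoming ligand ⇌ leaving ligand + complex with one exchanged (K = 180, k = 67.2 M⁻¹ s⁻¹)
    complex with one exchanged + incoming ligand ⇌ leaving ligand + complex with two exchanged (K = 89.3, k = 203 M⁻¹ s⁻¹)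
    protic impurity + starting complex → quenched substrate (k = 2640 M⁻¹ s⁻¹)
    crystals ⇌ leaving ligand, rate k4*(cs4 - [leaving ligand]) while solid is left; crystals form when [leaving ligand] > cs4 (solubility = 0.0190 mM, k = 0.796 s⁻¹)

- In teal the protic impurity, limiting reagent of its loss, has a half-life of 1.3 s at the charged amounts, stands at 0% by 6.00 min, and has left quenched substrate at 5.00%, the share of the charge above the ceiling.
- The exchanges ran on in teal, with half-lives by the forward step of 0.34 min for starting complex and 0.11 min for complex with one exchanged at the charged amounts, and 1.8 points under the ceiling remain at 6.00 min.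
- The ochre neighbour with 4.20 equiv of incoming ligand stands close to the ceiling at 94.7%, with 0.17% of starting complex left.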